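The slowness to watch is that of the step to product, the rate-limiting step. With reagent at full strength it takes substrate with a half-life of 91.7 s, while substrate and dormant form relax towards each other with a half-life of 1.21 s.

    substrate + reagent → product, rate k1*[substrate]*[reagent]^1.5 (k1 = 0.046 M⁻¹·⁵ s⁻¹, Ea1 = 42.0 kJ mol⁻¹)
    substrate ⇌ dormant form (K2 = 0.78, k2 = 0.25 s⁻¹, Ea2 = 75.0 kJ mol⁻¹, ΔH2 = 6.00 kJ mol⁻¹)
    (constants at 70 °C)

in all of them: time 1.0 min
- Thursday's: substrate 0.20 M; reagent 0.300 M (fed, over 40 s); temperature 70 °C; all else is in the flask from the start; the feed brings no volume worth counting
- Wednesday's: substrate 0.20 M (fed, over 40 s); reagent 0.300 M; temperature 70 °C; all else is in the flask from the start; the feed brings no volume worth counting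
- Friday's: substrate 0.20 M; reagent 0.300 M (fed, over 40 s); the addition at 40 °C, then warmed to 70 °C; the feed brings no volume worth counting
- Sunday's: substrate 0.20 M; reagent 0.300 M; temperature 70 °C; everything together at the start

* the best flask by amount of product, in percent of the substrate charged; "all alike" if 1.5 percentage points covers them all (Thursday's / Wednesday's / Friday's / Sunday's / all alike)
* amount of product at the end, in percent of the substrate charged, Thursday's
* amount of product at the end, in percent of the substrate charged, Wednesday's
* amount of product at the end, in percent of the substrate charged, Friday's
* amount of product at the end, in percent of the substrate charged, Sunday's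

- the list of constants is for 70 °C, to be carried to other temperatures by the activation energies and enthalpies

Start with Sunday's flask and work in logarithms, with every amount as a fraction of its charge. Take the main step by itself, reagent held at its charge (pseudo-first-order): the logarithm of the substrate fraction falls by 0.454, so 36.5% becomes product.

Now add the dormant form. The two forms relax towards each other far faster than the main step takes substrate, so I treat them as one pool, and a share 0.562 of that pool is free substrate. This gives the quantity to carry, the exposure: the fall in the natural logarithm of the pool over the run, with reagent at full strength and the free share applied, 0.255. My reckoned product for Sunday's flask comes down to 22.5%.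

Then add the reagent's own loss. That much product uses 15.0% of the reagent charge, and strength enters at the power 1.5. Averaging the rate between start and end multiplies the exposure by 0.892, which gives 0.227 and, as my figure for Sunday's, 20.3%.

Feeds shorten the exposure. In Wednesday's flask each portion of substrate stays 40.0 s on average. In Thursday's flask the rising reagent makes each feed second count 0.400 on average, so the run is worth 36.0 s. Friday's flask has the same rise in the cold, where the main step runs at 0.244 of its warm rate, so it is worth 23.9 s, taking the warming as instant and keeping the warm free share for the cold part as well. Before reagent loss, I get 15.6% for Wednesday's, 14.2% for Thursday's and 9.65% for Friday's, and my order puts Sunday's first.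

The forecast put Sunday's first, with 13.1% for Thursday's, 14.7% for Wednesday's, 9.7% for Friday's and 20.8% for Sunday's, saying that “the 1.5 order penalises slow reagent feeding more than slow substrate feeding”. The simulation gives Sunday's first, with 13.2% for Thursday's, 14.8% for Wednesday's, 9.63% for Friday's and 20.6% for Sunday's.

Sunday's 20.6% corresponds to an exposure of 0.231, against the 0.227 reckoned. At 1.00 min in Sunday's flask, the forward step to the dormant form takes substrate at 41 times the rate of the step to product, a half-life of 2.8 s against 1.9 min. Substrate stands there at 44% beside 35.0% of dormant form. For the neighbour of Sunday's charged with 0.51 M of reagent, the exposure scales to 0.565, and the same reagent correction gives 39.1%. The simulation gives 39.3%.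

(The numbers come from no measurement; the rest is arithmetic.)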